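**Retrosynthetic overview**

1. The route rests on the E-trisubstituted C11=C12 alkene, whose C12 methyl is cis to the acetoxy carbon C10. A temporary 5-membered 1,2-oxaborole ring (O10–B–C12=C11–C10) holds that geometry; boron is then exchanged for CH3 with retention (Suzuki–Miyaura, MeI), followed by C10 acetylation and C15 desilylation.
2. Key disconnection at C11=C12: ring-closing metathesis within the mixed boronic ester of allylic alcohol 11 (C5–C11, C10 stereocentre) and alkenylboronic acid 23 (C12–C19, C15/C16 stereocentres).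
3. Alcohol 11: B-alkyl Suzuki coupling at C6–C7 of 3-ethenylfuran with the E-alkenyl iodide 9. Iodide 9 comes from (S)-epichlorohydrin by acetylide opening, sulfonium-ylide homologation and zirconium-catalysed carboalumination.
4. Boronic acid 23: from pent-4-yn-1-ol by hydrobromination, Johnson–Claisen rearrangement (E C15=C16), Shi epoxidation and epoxide-opening lactonisation (C15, C16), silylation, Miyaura borylation and pinacol cleavage.
5. Ring order: furan bought in; γ-lactone in step 11; oxaborole in step 15, opened again in step 16.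

Key step: step 15

Assumption: atom numbers C1–C19 follow the natural-product numbering (furan C1–C4, C10 the acetoxy carbon, C15 the carbinol, C16 the quaternary lactone carbon, C19 the lactone carbonyl); the target is 10S,15R,16S with both chain alkenes E.

**Route**

Step 1
Reactants: 1 furan-3-carbaldehyde
Product: 2 3-ethenylfuran
Conditions: Ph3PCH3Br, n-BuLi, Et2O, 0 °C → rt; distilled and kept as a THF solution
Reagents that add atoms: methyltriphenylphosphonium bromide, C[P+](c1ccccc1)(c1ccccc1)c1ccccc1.[Br-]
Why: Wittig methylenation of an aromatic aldehyde with the non-stabilised ylide is routine, and the volatile product is handled in solution.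

Step 2
Reactants: 3 (S)-epichlorohydrin
Product: 4 (2S)-1-chloro-5-(trimethylsilyl)pent-4-yn-2-ol
Conditions: Me3SiC≡CH, n-BuLi, THF, −78 °C; BF3·OEt2; then 3, −78 °C; H2O
Reagents that add atoms: ethynyltrimethylsilane, C#C[Si](C)(C)C
Why: BF3-assisted SN2 opening of the epoxide by the lithium acetylide at the unsubstituted ring carbon leaves the C–O stereocentre (the future C10) and the chloride untouched.

Step 3
Reactants: 4 (2S)-1-chloro-5-(trimethylsilyl)pent-4-yn-2-ol
Product: 7 (3S)-hex-1-en-5-yn-3-ol, via terminal epoxide 5 (not isolated), via C-silyl enynol 6 (not isolated)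
Conditions: Me3S+ I− (3.5 equiv), n-BuLi (3.3 equiv), THF, −20 °C → rt; then MeOH, K2CO3, rt
Reagents that add atoms: trimethylsulfonium iodide, C[S+](C)C.[I-]
Why: The alkoxide of 4 closes epoxide 5 by displacing chloride, dimethylsulfonium methylide opens 5 at its CH2 terminus and the β-alkoxy sulfonium salt eliminates Me2S to the allylic alcohol (epoxide-to-allylic-alcohol homologation with a sulfonium ylide), after which methanolic K2CO3 removes the C-silyl group; the C–O stereocentre is never broken.

Step 4
Reactants: 7 (3S)-hex-1-en-5-yn-3-ol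
Product: 9 (3S,5E)-6-iodo-5-methylhexa-1,5-dien-3-ol, via alkenylalane 8 (not isolated)
Conditions: AlMe3 (3 equiv), Cp2ZrCl2 (0.3 equiv), CH2Cl2, 0 °C → rt; then I2, THF, −30 → 0 °C; aq. potassium sodium tartrate
Reagents that add atoms: trimethylaluminium, C[Al](C)C; iodine, II
Why: Negishi zirconium-catalysed carboalumination adds Me–Al syn across the terminal alkyne with methyl at the internal carbon (the aluminium alkoxide is tolerated and the monosubstituted alkene is much slower), and iodinolysis of the C–Al bond with retention should give the E iodide that defines the C7=C8 geometry.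

Step 5
Reactants: 2 3-ethenylfuran; 9 (3S,5E)-6-iodo-5-methylhexa-1,5-dien-3-ol
Product: 11 (3S,5E)-8-(furan-3-yl)-5-methylocta-1,5-dien-3-ol, via B-alkyl-9-BBN 10 (not isolated)
Conditions: 2 (1.6 equiv), 9-BBN-H (1.5 equiv), THF, 0 °C → rt; then 9, PdCl2(dppf) (5 mol %), AsPh3, Cs2CO3, DMF/H2O, rt
Reagents that add atoms: none
Why: 9-BBN hydroborates the vinyl group of 2 at its terminus and the B-alkyl Suzuki–Miyaura coupling joins C6 to C7 with retention of the alkenyl iodide geometry; 2 is kept in excess over the borane so that no B–H remains for the vinyl group of 9.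

Step 6
Reactants: 12 pent-4-yn-1-ol
Product: 13 4-bromopent-4-en-1-ol
Conditions: Et4NBr, anhydrous HBr (Et4N+ HBr2− formed in situ), CH2Cl2, 40 °C
Reagents that add atoms: hydrogen bromide, Br
Why: Ionic Markovnikov hydrobromination of the terminal alkyne by the hydrogen dibromide anion should give the 2-bromo-1-alkene, which fixes the later position of boron at C12.

Step 7
Reactants: 13 4-bromopent-4-en-1-ol
Product: 14 4-bromopent-4-enal
Conditions: TEMPO (10 mol %), PhI(OAc)2, CH2Cl2, rt
Reagents that add atoms: none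
Why: Oxoammonium (TEMPO) oxidation stops at the aldehyde and leaves the bromoalkene alone.

Step 8
Reactants: 14 4-bromopent-4-enal
Product: 15 6-bromo-2-methylhepta-1,6-dien-3-ol (racemate)
Conditions: CH2=C(CH3)MgBr, THF, −78 → 0 °C; H2O
Reagents that add atoms: isopropenylmagnesium bromide, C=C(C)[Mg]Br
Why: Grignard 1,2-addition to the aldehyde at low temperature; the carbinol is made racemic on purpose because it is erased in step 9.

Step 9
Reactants: 15 6-bromo-2-methylhepta-1,6-dien-3-ol
Product: 17 ethyl (4E)-8-bromo-4-methylnona-4,8-dienoate, via ketene acetal 16 (not isolated)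
Conditions: CH3C(OEt)3, EtCO2H (cat.), 140 °C, EtOH distilled off
Reagents that add atoms: triethyl orthoacetate, CCOC(C)(OCC)OCC
Why: Johnson–Claisen rearrangement through ketene acetal 16: the chair transition state with the bromobutenyl chain equatorial should deliver the E trisubstituted C15=C16 alkene and the two-carbon ester arm (C17–C19).

Step 10
Reactants: 17 ethyl (4E)-8-bromo-4-methylnona-4,8-dienoate
Product: 18 ethyl 3-[(2R,3R)-3-(3-bromobut-3-en-1-yl)-2-methyloxiran-2-yl]propanoate
Conditions: D-fructose-derived Shi ketone (1,2:4,5-di-O-isopropylidene-β-D-erythro-2,3-hexodiulo-2,6-pyranose, 0.3 equiv), KHSO5 (as 2KHSO5·KHSO4·K2SO4), K2CO3, Bu4NHSO4, MeCN/CH2(OMe)2, aq. Na2B4O7 buffer (pH about 10.5), 0 °C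
Reagents that add atoms: potassium peroxymonosulfate, [K+].[O-]S(=O)(=O)OO
Why: Shi epoxidation: the dioxirane of the D-fructose-derived ketone attacks the electron-rich E trisubstituted alkene through the spiro transition state to give the (R,R)-epoxide, which sets C15 and the configuration at C16 that step 11 inverts, while the electron-poor 1,1-disubstituted bromoalkene should not react.

Step 11
Reactants: 18 ethyl 3-[(2R,3R)-3-(3-bromobut-3-en-1-yl)-2-methyloxiran-2-yl]propanoate
Product: 20 (5S)-5-[(1R)-4-bromo-1-hydroxypent-4-en-1-yl]-5-methyloxolan-2-one, via epoxy acid 19 (not isolated)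
Conditions: LiOH, THF/H2O, 0 °C → rt; then aq. HCl to pH 2–3, rt; CSA (cat.), CH2Cl2, rt to complete the closure
Reagents that add atoms: lithium hydroxide, [Li+].[OH-]
Why: Saponification gives epoxy acid 19, and on acidification the carboxyl group opens the protonated epoxide 5-exo at the tertiary carbon with inversion (epoxy-acid lactonisation), so that C16 becomes S while the C15–O bond and its R configuration are kept.

Step 12
Reactants: 20 (5S)-5-[(1R)-4-bromo-1-hydroxypent-4-en-1-yl]-5-methyloxolan-2-one
Product: 21 (5S)-5-[(1R)-4-bromo-1-(triethylsilyloxy)pent-4-en-1-yl]-5-methyloxolan-2-one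
Conditions: Et3SiOTf, 2,6-lutidine, CH2Cl2, −78 → 0 °C
Reagents that add atoms: triethylsilyl trifluoromethanesulfonate, CC[Si](CC)(CC)OS(=O)(=O)C(F)(F)F
Why: A silyl triflate with a hindered pyridine base silylates the congested secondary alcohol at low temperature without touching the lactone.

Step 13
Reactants: 21 (5S)-5-[(1R)-4-bromo-1-(triethylsilyloxy)pent-4-en-1-yl]-5-methyloxolan-2-one
Product: 22 (5S)-5-methyl-5-[(1R)-4-(4,4,5,5-tetramethyl-1,3,2-dioxaborolan-2-yl)-1-(triethylsilyloxy)pent-4-en-1-yl]oxolan-2-one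
Conditions: B2pin2, PdCl2(PPh3)2 (3 mol %), PPh3 (6 mol %), KOPh, toluene, 50 °C
Reagents that add atoms: bis(pinacolato)diboron, CC1(C)OB(OC1(C)C)B1OC(C)(C)C(C)(C)O1
Why: Miyaura borylation of the alkenyl bromide (oxidative addition, phenoxide-assisted transmetalation with B2pin2, reductive elimination) puts boron exactly where bromine was, so no regiochemical question arises.

Step 14
Reactants: 22 (5S)-5-methyl-5-[(1R)-4-(4,4,5,5-tetramethyl-1,3,2-dioxaborolan-2-yl)-1-(triethylsilyloxy)pent-4-en-1-yl]oxolan-2-one
Product: 23 [(5R)-5-[(2S)-2-methyl-5-oxooxolan-2-yl]-5-(triethylsilyloxy)pent-1-en-2-yl]boronic acid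
Conditions: NaIO4, NH4OAc, acetone/H2O, rt; used at once
Reagents that add atoms: water, O
Why: Periodate cleaves the pinacol released in the hydrolysis equilibrium of the boronic ester and so drives the conversion to the free boronic acid under near-neutral conditions that the silyl ether and the lactone should survive.

Step 15
Reactants: 11 (3S,5E)-8-(furan-3-yl)-5-methylocta-1,5-dien-3-ol; 23 [(5R)-5-[(2S)-2-methyl-5-oxooxolan-2-yl]-5-(triethylsilyloxy)pent-1-en-2-yl]boronic acid
Product: 25 (5S)-2-hydroxy-5-[(2E)-5-(furan-3-yl)-2-methylpent-2-en-1-yl]-3-{(3R)-3-[(2S)-2-methyl-5-oxooxolan-2-yl]-3-(triethylsilyloxy)propyl}-2,5-dihydro-1,2-oxaborole, via mixed boronic ester 24 (not isolated)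
Conditions: 23 (1.3 equiv), 4 Å molecular sieves, CH2Cl2 (0.05 M), rt; then second-generation Grubbs catalyst RuCl2(=CHPh)(H2IMes)(PCy3) (10 mol %), 40 °C, argon sparge
Reagents that add atoms: none
Why: Under dehydrating conditions 23 and 11 condense to the mixed boronic ester 24, which links the two terminal alkenes through O10–B–C12; the ruthenium benzylidene loads onto the monosubstituted vinyl group, the C11 alkylidene adds [2+2] to the 1,1-disubstituted C12=CH2 bond and the ruthenacyclobutane collapses by retro-[2+2] to the ring alkene and Ru=CH2, which leaves as ethene. The closest known reaction type is the boronate-tethered ring-closing metathesis of allylic alcohols with alkenylboronic acids or esters to cyclic alkenylboronic half-esters. The single ring formed, the 5-membered 2,5-dihydro-1,2-oxaborole (O, B, C12, C11, C10), closes by ring-closing metathesis at the new endocyclic C11=C12 bond, so C10 and boron are forced cis on the alkene. No stereocentre is created, and C10, C15 and C16 are not touched. The step needs site selectivity for the two tethered alkenes over the trisubstituted C7=C8 alkene and the furan, which is secured because C7=C8 is hindered and could only close a 4-membered ring; it also needs the ring product over dimerisation of 11, which the tether and the excess of 23 secure.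

Step 16
Reactants: 25 the 1,2-oxaborole of step 15
Product: 26 (5S)-5-[(1R,4E,6S,8E)-11-(furan-3-yl)-6-hydroxy-4,8-dimethyl-1-(triethylsilyloxy)undeca-4,8-dien-1-yl]-5-methyloxolan-2-one
Conditions: CH3I (5 equiv), Pd2(dba)3 (5 mol %), P(o-tol)3 (20 mol %), K2CO3, DMF (trace H2O), 60 °C; work-up at pH 4–5
Reagents that add atoms: iodomethane, CI
Why: Suzuki–Miyaura coupling: CH3I adds oxidatively to zerovalent palladium, the carbonate-activated cyclic alkenylboronate transmetalates with retention and reductive elimination forms the C12–CH3 bond, so the cis C10/boron relationship of the ring becomes the cis C10/methyl relationship of the E alkene; the hindered phosphine resists quaternisation by CH3I.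

Step 17
Reactants: 26 the C10 allylic alcohol of step 16
Product: 27 (5S)-5-[(1R,4E,6S,8E)-6-acetoxy-11-(furan-3-yl)-4,8-dimethyl-1-(triethylsilyloxy)undeca-4,8-dien-1-yl]-5-methyloxolan-2-one
Conditions: Ac2O, pyridine, DMAP (cat.), CH2Cl2, 0 °C → rt
Reagents that add atoms: acetic anhydride, CC(=O)OC(C)=O
Why: DMAP-catalysed acylation of the only free hydroxyl group (C10).

Step 18
Reactants: 27 the C10 acetate of step 17
Product: 28 10-acetylirciformonin B
Conditions: HF·pyridine, pyridine, THF, 0 °C → rt
Reagents that add atoms: none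
Why: Fluoride cleaves the triethylsilyl ether under buffered conditions that should spare the allylic acetate, the lactone and the furan.

**Compound list**

1 | furan-3-carbaldehyde | O=Cc1ccoc1 | starting material
2 | 3-ethenylfuran | C=Cc1ccoc1 | intermediate
3 | (S)-epichlorohydrin, (2S)-2-(chloromethyl)oxirane | ClC[C@@H]1CO1 | starting material
4 | (2S)-1-chloro-5-(trimethylsilyl)pent-4-yn-2-ol | ClC[C@@H](O)CC#C[Si](C)(C)C | intermediate
5 | trimethyl{3-[(2S)-oxiran-2-yl]prop-1-yn-1-yl}silane (not isolated) | C[Si](C)(C)C#CC[C@H]1CO1 | intermediate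
6 | (3S)-6-(trimethylsilyl)hex-1-en-5-yn-3-ol (not isolated) | C=C[C@@H](O)CC#C[Si](C)(C)C | intermediate
7 | (3S)-hex-1-en-5-yn-3-ol | C=C[C@@H](O)CC#C | intermediate
8 | {(1E,4S)-4-[(dimethylalumanyl)oxy]-2-methylhexa-1,5-dien-1-yl}dimethylalumane (not isolated) | C=C[C@@H](O[Al](C)C)C/C(C)=C/[Al](C)C | intermediate
9 | (3S,5E)-6-iodo-5-methylhexa-1,5-dien-3-ol | C=C[C@@H](O)C/C(C)=C/I | intermediate
10 | 9-[2-(furan-3-yl)ethyl]-9-borabicyclo[3.3.1]nonane (not isolated) | C1CCC2CCCC1B2CCc1ccoc1 | intermediate
11 | (3S,5E)-8-(furan-3-yl)-5-methylocta-1,5-dien-3-ol | C=C[C@@H](O)C/C(C)=C/CCc1ccoc1 | intermediate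
12 | pent-4-yn-1-ol | C#CCCCO | starting material
13 | 4-bromopent-4-en-1-ol | C=C(Br)CCCO | intermediate
14 | 4-bromopent-4-enal | C=C(Br)CCC=O | intermediate
15 | 6-bromo-2-methylhepta-1,6-dien-3-ol (racemate) | C=C(C)C(O)CCC(Br)=C | intermediate
16 | 6-bromo-3-[(1-ethoxyethenyl)oxy]-2-methylhepta-1,6-diene (racemate, not isolated) | C=C(OCC)OC(CCC(Br)=C)C(C)=C | intermediate
17 | ethyl (4E)-8-bromo-4-methylnona-4,8-dienoate | CCOC(=O)CC/C(C)=C/CCC(Br)=C | intermediate
18 | ethyl 3-[(2R,3R)-3-(3-bromobut-3-en-1-yl)-2-methyloxiran-2-yl]propanoate | CCOC(=O)CC[C@@]1(C)O[C@@H]1CCC(Br)=C | intermediate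
19 | 3-[(2R,3R)-3-(3-bromobut-3-en-1-yl)-2-methyloxiran-2-yl]propanoic acid (not isolated) | OC(=O)CC[C@@]1(C)O[C@@H]1CCC(Br)=C | intermediate
20 | (5S)-5-[(1R)-4-bromo-1-hydroxypent-4-en-1-yl]-5-methyloxolan-2-one | C=C(Br)CC[C@@H](O)[C@]1(C)CCC(=O)O1 | intermediate
21 | (5S)-5-[(1R)-4-bromo-1-(triethylsilyloxy)pent-4-en-1-yl]-5-methyloxolan-2-one | C=C(Br)CC[C@@H](O[Si](CC)(CC)CC)[C@]1(C)CCC(=O)O1 | intermediate
22 | (5S)-5-methyl-5-[(1R)-4-(4,4,5,5-tetramethyl-1,3,2-dioxaborolan-2-yl)-1-(triethylsilyloxy)pent-4-en-1-yl]oxolan-2-one | CC1(C)OB(OC1(C)C)C(=C)CC[C@@H](O[Si](CC)(CC)CC)[C@]2(C)CCC(=O)O2 | intermediate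
23 | [(5R)-5-[(2S)-2-methyl-5-oxooxolan-2-yl]-5-(triethylsilyloxy)pent-1-en-2-yl]boronic acid | OB(O)C(=C)CC[C@@H](O[Si](CC)(CC)CC)[C@]1(C)CCC(=O)O1 | intermediate
24 | (3S,5E)-8-(furan-3-yl)-5-methylocta-1,5-dien-3-yl hydrogen [(5R)-5-[(2S)-2-methyl-5-oxooxolan-2-yl]-5-(triethylsilyloxy)pent-1-en-2-yl]boronate (not isolated) | C=C[C@@H](OB(O)C(=C)CC[C@@H](O[Si](CC)(CC)CC)[C@]1(C)CCC(=O)O1)C/C(C)=C/CCc1ccoc1 | intermediate
25 | (5S)-2-hydroxy-5-[(2E)-5-(furan-3-yl)-2-methylpent-2-en-1-yl]-3-{(3R)-3-[(2S)-2-methyl-5-oxooxolan-2-yl]-3-(triethylsilyloxy)propyl}-2,5-dihydro-1,2-oxaborole | OB1O[C@@H](C/C(C)=C/CCc2ccoc2)C=C1CC[C@@H](O[Si](CC)(CC)CC)[C@]3(C)CCC(=O)O3 | intermediate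
26 | (5S)-5-[(1R,4E,6S,8E)-11-(furan-3-yl)-6-hydroxy-4,8-dimethyl-1-(triethylsilyloxy)undeca-4,8-dien-1-yl]-5-methyloxolan-2-one | O[C@H](/C=C(\C)CC[C@@H](O[Si](CC)(CC)CC)[C@]1(C)CCC(=O)O1)C/C(C)=C/CCc1ccoc1 | intermediate
27 | (5S)-5-[(1R,4E,6S,8E)-6-acetoxy-11-(furan-3-yl)-4,8-dimethyl-1-(triethylsilyloxy)undeca-4,8-dien-1-yl]-5-methyloxolan-2-one | CC(=O)O[C@H](/C=C(\C)CC[C@@H](O[Si](CC)(CC)CC)[C@]1(C)CCC(=O)O1)C/C(C)=C/CCc1ccoc1 | intermediate
28 | 10-acetylirciformonin B, (5S)-5-[(1R,4E,6S,8E)-6-acetoxy-11-(furan-3-yl)-1-hydroxy-4,8-dimethylundeca-4,8-dien-1-yl]-5-methyloxolan-2-one | CC(=O)O[C@H](/C=C(\C)CC[C@@H](O)[C@]1(C)CCC(=O)O1)C/C(C)=C/CCc1ccoc1 | target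

**Step count and risks**

Total: 18 steps. Longest linear sequence: 13 steps (steps 6–18, from pent-4-yn-1-ol).

Most likely to fail, in this order:

1. Step 15 (tethered ring-closing metathesis). The mixed ester may form incompletely and the carbene may close slowly onto the hindered 1,1-disubstituted alkenylboron, so that the allylic alcohol dimerises by cross-metathesis or isomerises to the ketone through ruthenium hydrides. The fallback is an untethered cross-metathesis with the methyl group already in place; it sets out from 21 and 11 and comes back at 26. Negishi coupling of bromide 21 with CH3ZnCl and Pd(PPh3)4 in THF should give (5S)-5-methyl-5-[(1R)-4-methyl-1-(triethylsilyloxy)pent-4-en-1-yl]oxolan-2-one F1. Cross-metathesis of an excess of this 2-methyl-1-alkene with 11 (second-generation Hoveyda–Grubbs catalyst RuCl2(=CH-C6H4-2-OiPr)(H2IMes), CH2Cl2, 40 °C) should then give 26 with loss of ethene. The geometry would rest only on the thermodynamic preference for the E isomer, so separation from the Z isomer would have to be accepted.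

2. Step 16 (methylation of the alkenylboron). Protodeboronation of the cyclic alkenylboronate under the basic conditions may outrun transmetalation of the hindered trisubstituted alkenyl group to the methylpalladium intermediate. The fallback reverses the polarity of the coupling; it sets out from 25 and comes back at 26. Iododeboronation of 25 with I2 and aqueous NaOH in THF at 0 °C, which goes with retention for alkenylboronic acids, should give (5S)-5-[(1R,4Z,6S,8E)-11-(furan-3-yl)-6-hydroxy-4-iodo-8-methyl-1-(triethylsilyloxy)undeca-4,8-dien-1-yl]-5-methyloxolan-2-one F2. N-Iodosuccinimide is avoided because it would iodinate the furan; the boronate complex is the more reactive site towards I2. Negishi methylation of F2 (excess CH3ZnCl, PdCl2(dppf), THF) should give 26 with retention.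

3. Step 14 (release of the boronic acid). Oxidative cleavage of the hindered pinacol ester may be sluggish, the silyl ether may be lost in the aqueous medium, and the alkenylboronic acid may protodeboronate or form anhydrides during isolation. The fallback is a transesterification route; it sets out from 22 and comes back at 23. Diethanolamine in Et2O should precipitate the chelated boronate 2-[(5R)-5-[(2S)-2-methyl-5-oxooxolan-2-yl]-5-(triethylsilyloxy)pent-1-en-2-yl]-1,3,6,2-dioxazaborocane F3, which is purified by filtration. Brief two-phase hydrolysis (0.1 M HCl, Et2O, 0 °C) should release 23 just before step 15.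

**Further compounds**

F1 | step 15 | (5S)-5-methyl-5-[(1R)-4-methyl-1-(triethylsilyloxy)pent-4-en-1-yl]oxolan-2-one | C=C(C)CC[C@@H](O[Si](CC)(CC)CC)[C@]1(C)CCC(=O)O1
F2 | step 16 | (5S)-5-[(1R,4Z,6S,8E)-11-(furan-3-yl)-6-hydroxy-4-iodo-8-methyl-1-(triethylsilyloxy)undeca-4,8-dien-1-yl]-5-methyloxolan-2-one | O[C@H](/C=C(\I)CC[C@@H](O[Si](CC)(CC)CC)[C@]1(C)CCC(=O)O1)C/C(C)=C/CCc1ccoc1
F3 | step 14 | 2-[(5R)-5-[(2S)-2-methyl-5-oxooxolan-2-yl]-5-(triethylsilyloxy)pent-1-en-2-yl]-1,3,6,2-dioxazaborocane | C=C(CC[C@@H](O[Si](CC)(CC)CC)[C@]1(C)CCC(=O)O1)[B-]23OCC[NH+]2CCO3
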